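**Retrosynthetic overview**
1. There is one disconnection, at the ester acyl C–O bond. It gives docosanoic acid (1) and 3-(4-hydroxyphenyl)propan-1-ol (2), both catalogue chemicals, so every C–C bond is bought.
2. Forward, a protecting-group-free catalytic dehydrative esterification passes 1 through two catalyst-bound acyl donors (3, 4) to the primary OH of 2. This gives target 5, with water as the only by-product.
3. The one selectivity issue is aliphatic OH versus phenol OH. It is handled kinetically (the neutral primary OH is the better nucleophile) and thermodynamically (aryl esters are active esters that transfer back to the alcohol).
4. No ring is formed, since the benzene ring arrives with 2, and there are no stereocentres.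

Assumption: the target has no stereocentre and no stereogenic double bond. It is achiral and exists as one compound only, so nothing has to be set or resolved.

**Step 1**
Reactants: 1 docosanoic acid; 2 3-(4-hydroxyphenyl)propan-1-ol
Product: 5 3-(4-hydroxyphenyl)propyl docosanoate, via acyloxyboron mixed anhydride 3 (not isolated), via acyloxypyridinium boronate ion pair 4 (not isolated)
Conditions: 1 (1.0 equiv), 2 (1.1 equiv), 3,5-(CF3)2C6H3B(OH)2 (10 mol %), 4-(dimethylamino)pyridine N-oxide (10 mol %), toluene (0.3 M), azeotropic reflux through 4 Å MS, N2, 16 h; silica plug, recrystallise (EtOH)
Reagents that add atoms: none
Why: Proposed new method: cooperative arylboronic acid/pyridine N-oxide catalysed dehydrative O-acylation of an alcohol, in which the electron-poor boronic acid condenses reversibly with 1 to the mixed anhydride 3 (water leaves with the azeotrope), the strongly O-nucleophilic 4-(dimethylamino)pyridine N-oxide attacks the acyl carbon of 3 to give the much more electrophilic acyloxypyridinium ion pair 4, and the boronate counter-ion serves as general base while the primary OH of 2 takes the acyl group and both catalysts are returned; the phenol stays free because no base able to form phenoxide is present, the neutral aliphatic OH is the better nucleophile, and any aryl ester that forms is itself an active ester that the N-oxide re-routes to the thermodynamically preferred alkyl ester; the closest known reaction types are boronic acid/4-(dimethylamino)pyridine N-oxide co-catalysed direct amidation (amine nucleophiles only) and the Shiina esterification (N-oxide acyl transfer to an alcohol from a stoichiometric aromatic mixed anhydride), and the new element is a catalytic boron mixed anhydride used to acylate an alcohol with an unactivated fatty acid; no stereocentre is created.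

**Compound list**
1 | docosanoic acid (behenic acid) | CCCCCCCCCCCCCCCCCCCCCC(=O)O | starting material
2 | 3-(4-hydroxyphenyl)propan-1-ol | OCCCc1ccc(O)cc1 | starting material
3 | [3,5-bis(trifluoromethyl)phenyl](hydroxy)boranyl docosanoate (acyloxyboron mixed anhydride) | CCCCCCCCCCCCCCCCCCCCCC(=O)OB(O)c1cc(C(F)(F)F)cc(C(F)(F)F)c1 | intermediate
4 | 1-(docosanoyloxy)-4-(dimethylamino)pyridin-1-ium [3,5-bis(trifluoromethyl)phenyl](hydroxy)boranolate (ion pair) | CCCCCCCCCCCCCCCCCCCCCC(=O)O[n+]1ccc(N(C)C)cc1.OB([O-])c1cc(C(F)(F)F)cc(C(F)(F)F)c1 | intermediate
5 | 3-(4-hydroxyphenyl)propyl docosanoate | CCCCCCCCCCCCCCCCCCCCCC(=O)OCCCc1ccc(O)cc1 | target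

**Total step count:** 1
**Longest linear sequence:** 1

**Steps most likely to fail**
The route has a single step, so the ranking has one entry.

Step 1 is the proposed new step, and it carries three risks:
- Alcohol 2 may tie up the boronic acid as its boronic ester under the dehydrating conditions.
- Acyl transfer from 4 to a neutral alcohol may be much slower than to an amine.
- Boron-assisted acylation of the phenol could give some aryl ester or diester before equilibration.

The fallback is known chemistry that reverses the polarity of the bond formation. It sets out from 2, with 1 as partner, and comes back to the route at 5. It is a Mitsunobu reaction with PPh3 (1.2 equiv) and diisopropyl azodicarboxylate (1.2 equiv, added last, dropwise) in THF at 0 °C to room temperature. These reagents convert the primary OH of 2 into [3-(4-hydroxyphenyl)propoxy]triphenylphosphonium docosanoate F1. The carboxylate of this salt then displaces the phosphine oxide at the primary carbon (SN2), so the alkyl C–O bond is made instead of the acyl C–O bond.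

The phenol needs no protection in the fallback. It cannot act as the electrophile, and as the far weaker acid (pKa about 10 against about 5 for 1) it is not the nucleophile while the carboxylate is present. Chromatography then gives 5.

**Further compounds**
F1 | step 1 | [3-(4-hydroxyphenyl)propoxy]triphenylphosphonium docosanoate | CCCCCCCCCCCCCCCCCCCCCC(=O)[O-].Oc1ccc(CCCO[P+](c2ccccc2)(c2ccccc2)c2ccccc2)cc1
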